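How much double product stands at the end of birch, ash and maple, three flasks that differ in their charge of coupling partner?

* how much double product is there at the end, in percent of the substrate charged: for each flask in turn (birch, ash, maple)

common to all: substrate 20 mM
- Wednesday's: coupling partner 2.2 equiv; scavenger 1.5 equiv; run made earlier
- Monday's: coupling partner 4.8 equiv; scavenger 1.5 equiv; run made earlier
- birch: coupling partner 1.50 equiv; scavenger 1.50 equiv; time 10 h
- ash: coupling partner 2.00 equiv; scavenger 1.50 equiv; time 10 h
- maple: coupling partner 3.00 equiv; scavenger 1.50 equiv; time 10 h

- Wednesday's (time / h: double product / %, substrate / %): 0.417: 62, 12; 0.833: 66, 12; 1.33: 66, 10; 2.50: 66, 12; 5.00: 65, 17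
- Monday's (time / h: double product / %, substrate / %): 0.417: 79, 3; 0.833: 89, 1; 1.33: 91, 0; 2.50: 96, 0; 5.00: 96, 3

(scatter of a reading: 2 percentage points)

- a reading of substrate is of its free form alone

Keep a ledger of the coupling partner, taken here as the limiting reagent. On Wednesday's run double product reads 66% at 0.833 h and 65% at 5.00 h, so treat the books as closed. Enter the readings at 2.50 h, double product 66% and substrate 12%, and count the rest as mono adduct. Each double product took two partners and each mono adduct one:

used = 1 + double product − substrate = 154% of the substrate charged

lost = charge − used = 0.660 equiv

Suppose the loss is partner meeting partner. Take as a working guess, from this one run, that lost over used grows in step with the charge: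

lost / (used × charge) = 0.195 per equiv

Call this the waste ratio. Turned round, it gives the partner used:

used = charge / (1 + waste ratio × charge)

birch 1.16, ash 1.44, maple 1.89 equiv

Monday's reckons to 2.48 equiv, more than the 2 a substrate can take, so the guess fails there, and its readings at 2.50 h give 196% of the substrate charged. To turn used partner into double product, draw a straight line between Wednesday's and Monday's points, with slope 0.714:

birch 38.9%, ash 58.8%, maple 91.2%

The forecast differs from this reckoning with 31%, 54% and 90%, holding that “Whether that loss is proportional or fixed can't be separated from these runs”.

The flasks give 44.7%, 60.7% and 83.5%.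

    substrate + released group ⇌ idle adduct, settled at all times (K = 1300 M⁻¹)
    scavenger + released group → scavenged by-product (k = 2.00 M⁻¹ s⁻¹)
    coupling partner + mono adduct → double product + released group (k = 0.170 M⁻¹ s⁻¹)
    2 coupling partner → homo dimer (k = 0.0250 M⁻¹ s⁻¹)
    substrate + coupling partner → mono adduct + released group (k = 0.200 M⁻¹ s⁻¹)

In ash the main reason for the shortfall is the loss of two coupling partner to homo dimer: the same run without that step ends at 97.1% instead of 60.7%. Ash's 5.72 mM of homo dimer holds 0.572 equiv of partner, against 1.43 equiv used, so its waste ratio is 0.200 per equiv. Maple's 12.6 mM of homo dimer holds 1.26 equiv against 1.74 equiv used, so the waste ratio does not stand still but is higher than ash's, at 0.242 per equiv.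

(The runs come from a simulation for substances that don't exist, noise included.)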